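## Structural features

Kanzonol T (22) is an isoflavone: ring A (benzene) and ring C (4-pyranone) form a chromen-4-one, and ring B is attached to C3 through C1'. Ring A is substituted everywhere except C8: the hydroxyls at C5 and C7 flank a saturated 3-hydroxy-3-methylbutyl chain at C6. Ring B is a 1,2,3,4-tetrasubstituted benzene in which C2' carries a free OH and C3'/C4' are fused to a 2,2-dimethyl-2H-pyran with its oxygen on C4' and its C=C starting at C3' (an angular chromene), so that C5' and C6' are the only CH positions. The molecule has no stereocentre, so no stereocentres adjoin and nothing has to be set. The fragile groups are the tertiary alcohol (it ionises in acid and can then close onto O5 or O7 as a chroman), the chromene C=C (acid, hydrogenation, electrophiles), C2 of the chromone (amines, hydroxide, alkoxide) and three phenols. The real difficulty is regiochemical and arises twice: the chain must sit at C6 and not C8, and ring B needs four contiguous substituents with the pyran fused in the angular sense. The key step exploits that C3'–C6' together with the fused pyran are the diene carbons C4a, C8a, C8 and C7 of a pyran-fused 2-pyrone, while C1'–C2'(O) is an oxygen-substituted alkyne. Joining C1' to C6' and C2' to C3' and expelling CO2 creates ring B with every substituent placed by connectivity.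

## Logic of the disconnections

22 is traced back to 21 by cutting four O–Si bonds (O5, O7, O2' and the side-chain oxygen). All hydroxyls must be masked in the key step, and the tertiary alcohol rules out acid-labile groups, so only fluoride-labile groups are used. Nothing is gained in skeleton, but the unmasking is one mild step. The forward step must not open the chromone, hence buffered fluoride.

21 is cut at C1'–C6' and C2'–C3', with CO2 put back as a lactone bridge (20), which gives 15 and 19. Fused numbering of 19 is O1, C2, C3, C4, C4a, C5(=O), O6, C7, C8, C8a; C7 becomes C6' and C4a becomes C3'. Cutting here removes ring B, its four contiguous substituents and the angular fusion in one stroke, leaving a bicyclic lactone and an alkyne on an intact chromone. The forward step must give a single orientation, use the pyrone diene and not the 2H-pyran diene, and be fast enough for the ynol ether to survive.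

19 is cut at C4–C4a and O1–C2, which leads through 18 to 16 and 17. This is a formal [3+3] annulation of two commercial compounds. It requires condensation at C3 of 16 and ring closure through the C4 oxygen.

15 is cut at the C3–C(sp) bond, giving 11 and 14. The sensitive ynol ether is thus introduced last, under mild conditions, on a fully protected chromone. The forward coupling must tolerate a terminal silyl ynol ether and must not let an amine open the chromone.

14 is cut at O–Si and traced through 13 to 12, whose two bromines and ethoxy group are lost as the triple bond forms. The forward step must silylate the ynolate on oxygen, not on carbon.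

11 is cut at O1–C2, C2–C3 and C3–I, which leads through 10 to 9. One carbon comes from an amide acetal, and iodination and ring closure occur together. The demand is that exactly one phenol is free and that it lies para to the chain, so that the chain ends up at C6.

9 is cut at the benzyl–oxygen bond and, after putting back the triple bond (8), at the aryl–alkynyl bond, giving 5 and 7. The five-carbon chain thus comes from a commercial alkynol, and one hydrogenation both saturates the chain and frees the phenol. The coupling has to proceed at an iodide with two ortho silyloxy groups.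

7 is cut at O–Si to 6. The tertiary alcohol is protected before it enters the main line.

5 is traced through 4, 3 and 2 to 1 by cutting O–Si (O5), C–I, O–benzyl and O–Si (O7). The three oxygens of symmetrical 1 are told apart by acidity and hydrogen bonding: the para oxygen is silylated first, one ortho oxygen is benzylated, and the remaining free phenol directs iodine to its own ortho position. Each forward step must be regioselective, and the benzyl ether must stay until the hydrogenation.

## Other disconnections considered

Alternative 1: The cut is O1–C8a and C4–C4a, with ring A as an aryne and ring B as a formylacetate. In the forward step CsF converts the ortho-silyl aryl triflate A2 into the aryne A3; the enolate oxygen of formylacetate A4 adds to it and the resulting aryl anion acylates on the ester, closing ring C to give A1.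
- In its favour: the union is late and convergent, and ring C is closed in one operation. The 5-alkoxy group next to the triple bond of A3 should steer the oxygen nucleophile to the remote carbon, which is the required orientation. On this point it is at least the equal of the chosen plan, whose orientation rests on an untested polar match.
- Against it here: A1 needs acid to lose three methoxymethyl groups next to a tertiary alcohol that cyclises onto O5 or O7 in acid. C-arylation of the ambident enolate competes with O-arylation. A2 is a pentasubstituted arene that must be made with the same C6/C8 control as 9 plus a silyl triflate. A4 already contains the angular chromene, whose regiochemistry must be solved separately.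
- Comparison: the mechanism is closer to known aryne chemistry than step 12, and the step count is similar or higher. Structurally the chosen plan is better because it makes the 1',2',3',4' pattern in the ring-forming step itself and ends with fluoride instead of acid.

Alternative 2: The cut is C7–C8 and C5–C6, so ring A is built last on a preformed ring C. In the forward step the 2-methyl group of pyranone ester A6 is deprotonated and attacks lactone A7; the new enolate then closes on the ester in a Claisen–Dieckmann sequence that aromatises to A5.
- In its favour: O5, O7 and the C6 chain are fixed by connectivity, and the tertiary alcohol is released by the lactone opening without any protecting group. For ring A this is the better plan, because the chosen route spends a temporary benzyl group and a directed iodination on the same problem. Only one allyl group has to be removed at the end.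
- Against it here: after the first acylation the C8 methylene is the more acidic site, while ring closure needs the carbanion at C6. Several equivalents of strong base must coexist with a 4-pyranone that is electrophilic at C2 and with an allyl aryl ether that can isomerise. A6 itself needs a multistep synthesis that includes the angular chromene of ring B.
- Comparison: it is equal in convergence and better for ring A, but worse for ring B, which is the harder half of the molecule. Its key step is also a polyanion cascade whose site selectivity is no more certain than that of step 12.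

Alternative 3: The cut is C4–C3 and O1–C2. In the forward step salicylaldehyde A9 and silyl alkyne A10 are joined under [Cp*RhCl2]2 with Cu(OAc)2 by aldehyde C–H activation, alkyne insertion and C–O bond formation, giving A8.
- In its favour: it is catalytic and convergent, and the silyl group should place the aryl group at C3. The same fluoride step that removes the silyl ethers also removes the C2 silyl group, so the endgame is equal to that of the chosen plan. A9 needs the same differentiation of the ring A oxygens as 9, so the two plans are equal there as well.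
- Against it here: the formyl group of A9 is flanked by a bulky silyloxy group, which disfavours metalation and invites decarbonylation. A stoichiometric divalent copper oxidant at elevated temperature meets a free tertiary alcohol, aryl silyl ethers and the chromene. The insertion regiochemistry with an ortho-substituted aryl alkyne is less certain than with simple aryl alkynes. A10 again requires the angular chromene with an ortho oxygen.
- Comparison: the reaction type is established for simple salicylaldehydes, which is an advantage over step 12. Structurally it moves the ring B problem into a separate synthesis, and its step count is not lower.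

Key step: step 12

Assumption: anhydrous 1 (the commercial monohydrate, dried) and 16 are taken as commercially available, and 14 is taken to be a distillable liquid that can be stored cold under argon.

Remark: the atom mapping of the cycloaddition was checked (C7 and C4a of 19 become C6' and C3', the alkyne carbons become C1' and C2') and no connectivity had to be corrected. The protecting-group set of 15 and 21 is TBS on O5, TIPS on O7 and O2', and TES on the side-chain oxygen, because O7 is silylated first and must survive eight steps.

## Steps

Step 1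
Reactants: 1 2,4,6-trihydroxyacetophenone
Product: 2 1-[2,6-dihydroxy-4-(triisopropylsilyloxy)phenyl]ethanone
Conditions: TIPSCl (1.05 equiv), imidazole (2.2 equiv), DMF, 0 °C → rt
Reagents that add atoms: chlorotriisopropylsilane, CC(C)[Si](Cl)(C(C)C)C(C)C
Why: Selective O-silylation: the 4-OH is the most acidic hydroxyl and the only one neither hydrogen-bonded to nor flanked by the acetyl group, so the bulky silyl chloride should take it alone. TIPS is chosen because this oxygen (later O7) must last to the end and then fall to fluoride.

Step 2
Reactants: 2 1-[2,6-dihydroxy-4-(triisopropylsilyloxy)phenyl]ethanone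
Product: 3 1-[2-(benzyloxy)-6-hydroxy-4-(triisopropylsilyloxy)phenyl]ethanone
Conditions: BnOH (1.1 equiv), PPh3 (1.2 equiv), DIAD (1.2 equiv), THF, 0 °C → rt
Reagents that add atoms: benzyl alcohol, OCc1ccccc1
Why: Mitsunobu etherification of an acidic phenol under neutral conditions that spare the aryl silyl ether; once one ortho hydroxyl is benzylated the other is locked in a hydrogen bond to the ketone and should not react again. The benzyl ether marks the oxygen that will become O1.

Step 3
Reactants: 3 1-[2-(benzyloxy)-6-hydroxy-4-(triisopropylsilyloxy)phenyl]ethanone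
Product: 4 1-[6-(benzyloxy)-2-hydroxy-3-iodo-4-(triisopropylsilyloxy)phenyl]ethanone
Conditions: BnMe3N·ICl2 (1.05 equiv), CaCO3, CH2Cl2–MeOH, rt
Reagents that add atoms: benzyltrimethylammonium dichloroiodate, C[N+](C)(C)Cc1ccccc1.Cl[I-]Cl
Why: Electrophilic aromatic iodination ortho to a free phenol, the usual outcome with this reagent on 2-hydroxy-4,6-dialkoxyacetophenones; the site between OH and OTIPS is also less hindered than the one between OBn and OTIPS. Iodine thus enters the carbon that becomes C6.

Step 4
Reactants: 4 1-[6-(benzyloxy)-2-hydroxy-3-iodo-4-(triisopropylsilyloxy)phenyl]ethanone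
Product: 5 1-[6-(benzyloxy)-2-(tert-butyldimethylsilyloxy)-3-iodo-4-(triisopropylsilyloxy)phenyl]ethanone
Conditions: TBSOTf (1.3 equiv), 2,6-lutidine (2 equiv), CH2Cl2, –40 → 0 °C; aqueous NaHCO3 work-up
Reagents that add atoms: tert-butyldimethylsilyl trifluoromethanesulfonate, CC(C)(C)[Si](C)(C)OS(=O)(=O)C(F)(F)F
Why: Silyl triflate silylation of a hindered, chelated phenol; capping this oxygen (later O5) prevents benzofuran formation in the coupling that follows and leaves only one oxygen able to close ring C later. Any silyl enol ether of the methyl ketone should revert on work-up.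

Step 5
Reactants: 6 2-methylbut-3-yn-2-ol
Product: 7 triethyl[(2-methylbut-3-yn-2-yl)oxy]silane
Conditions: TESCl (1.2 equiv), imidazole (2.5 equiv), DMAP (cat.), DMF, rt
Reagents that add atoms: chlorotriethylsilane, CC[Si](Cl)(CC)CC
Why: Standard silylation of a tertiary propargylic alcohol; the TES ether protects the future side-chain hydroxyl through the coupling, enaminone and cycloaddition steps and is fluoride-labile.

Step 6
Reactants: 5 1-[6-(benzyloxy)-2-(tert-butyldimethylsilyloxy)-3-iodo-4-(triisopropylsilyloxy)phenyl]ethanone; 7 triethyl[(2-methylbut-3-yn-2-yl)oxy]silane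
Product: 8 1-[6-(benzyloxy)-2-(tert-butyldimethylsilyloxy)-3-[3-methyl-3-(triethylsilyloxy)but-1-yn-1-yl]-4-(triisopropylsilyloxy)phenyl]ethanone
Conditions: Pd(PPh3)2Cl2 (5 mol%), CuI (10 mol%), Et3N, DMF, 60 °C
Reagents that add atoms: none
Why: Sonogashira coupling of an aryl iodide with a terminal alkyne; the rod-shaped alkyne tolerates the two ortho silyloxy groups and nothing more basic than a tertiary amine meets the silyl ethers. All five carbons of the C6 chain arrive with the tertiary alcohol already protected.

Step 7
Reactants: 8 1-[6-(benzyloxy)-2-(tert-butyldimethylsilyloxy)-3-[3-methyl-3-(triethylsilyloxy)but-1-yn-1-yl]-4-(triisopropylsilyloxy)phenyl]ethanone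
Product: 9 1-[2-(tert-butyldimethylsilyloxy)-6-hydroxy-3-[3-methyl-3-(triethylsilyloxy)butyl]-4-(triisopropylsilyloxy)phenyl]ethanone
Conditions: H2 (1 atm), 10% Pd/C, EtOAc, rt
Reagents that add atoms: none
Why: Catalytic hydrogenation saturates the alkyne and hydrogenolyses the benzyl ether in the same operation, while silyl ethers and the hindered aryl ketone are inert under neutral conditions. The freed phenol lies para to the chain, so ring closure through it must place the chain at C6.

Step 8
Reactants: 9 1-[2-(tert-butyldimethylsilyloxy)-6-hydroxy-3-[3-methyl-3-(triethylsilyloxy)butyl]-4-(triisopropylsilyloxy)phenyl]ethanone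
Product: 11 5-(tert-butyldimethylsilyloxy)-3-iodo-6-[3-methyl-3-(triethylsilyloxy)butyl]-7-(triisopropylsilyloxy)-4H-chromen-4-one, via enaminone 10 (not isolated)
Conditions: Me2NCH(OMe)2 (3 equiv), PhMe, 80 °C; evaporate; I2 (1.5 equiv), pyridine (1.5 equiv), CHCl3, 0 °C → rt
Reagents that add atoms: N,N-dimethylformamide dimethyl acetal, COC(OC)N(C)C; iodine, II
Why: Condensation of the methyl ketone with the amide acetal gives enaminone 10; iodine attacks its electron-rich α-carbon and the only free phenol closes on the iminium carbon (6-exo-trig) with loss of dimethylamine, the standard enaminone route to 3-iodochromones. Because O5 is silylated, closure can only occur through the oxygen para to the chain.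

Step 9
Reactants: 12 ethyl dibromoacetate
Product: 14 (ethynyloxy)triisopropylsilane, via lithium ethynolate 13 (not isolated)
Conditions: t-BuLi (4.0 equiv), THF, –78 → 0 °C; TIPSCl (1.1 equiv), –78 °C → rt; distillation
Reagents that add atoms: chlorotriisopropylsilane, CC(C)[Si](Cl)(C(C)C)C(C)C
Why: Two bromine–lithium exchanges turn the α,α-dibromo ester into an ester dianion that expels lithium ethoxide to give the ynolate, the known ynolate synthesis from α,α-dibromo esters applied to the parent member. Bulky silyl chlorides are known to silylate ynolates on oxygen, giving the silyl ynol ether.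

Step 10
Reactants: 11 5-(tert-butyldimethylsilyloxy)-3-iodo-6-[3-methyl-3-(triethylsilyloxy)butyl]-7-(triisopropylsilyloxy)-4H-chromen-4-one; 14 (ethynyloxy)triisopropylsilane
Product: 15 5-(tert-butyldimethylsilyloxy)-6-[3-methyl-3-(triethylsilyloxy)butyl]-7-(triisopropylsilyloxy)-3-[(triisopropylsilyloxy)ethynyl]-4H-chromen-4-one
Conditions: Pd(PPh3)2Cl2 (5 mol%), CuI (5 mol%), Et3N (3 equiv), THF, rt, degassed; filtration through Et3N-deactivated silica
Reagents that add atoms: none
Why: Sonogashira coupling of the activated C3–I bond of a 3-iodochromone with a terminal ynol ether, a coupling known for alkoxyacetylenes. A tertiary amine is used because secondary amines open chromones at C2, and the product is kept cold and dry because the ynol ether hydrates easily.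

Step 11
Reactants: 16 4-hydroxy-2H-pyran-2-one; 17 3-methylbut-2-enal
Product: 19 2,2-dimethyl-2H,5H-pyrano[4,3-b]pyran-5-one, via oxatriene 18 (not isolated)
Conditions: (H3NCH2CH2NH3)(OAc)2 (10 mol%), MeOH, rt → 50 °C
Reagents that add atoms: none
Why: Knoevenagel condensation at C3 of the hydroxypyrone gives 1-oxatriene 18, which closes by oxa-6π electrocyclisation through the C4 oxygen (formal [3+3] annulation). This is the established route from 4-hydroxy-2-pyrones and enals to 2H-pyrano-fused 2-pyrones.

Step 12
Reactants: 15 5-(tert-butyldimethylsilyloxy)-6-[3-methyl-3-(triethylsilyloxy)butyl]-7-(triisopropylsilyloxy)-3-[(triisopropylsilyloxy)ethynyl]-4H-chromen-4-one; 19 2,2-dimethyl-2H,5H-pyrano[4,3-b]pyran-5-one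
Product: 21 5-(tert-butyldimethylsilyloxy)-3-[2,2-dimethyl-5-(triisopropylsilyloxy)-2H-chromen-6-yl]-6-[3-methyl-3-(triethylsilyloxy)butyl]-7-(triisopropylsilyloxy)-4H-chromen-4-one, via bridged lactone 20 (not isolated)
Conditions: 19 (1.5 equiv), AgNTf2 (10 mol%), 4 Å MS, ClCH2CH2Cl, rt → 60 °C (thermal variant: PhMe, 110 °C, sealed tube)
Reagents that add atoms: none
Why: Proposed new method: AgNTf2 should bind the electron-rich triple bond of 15 and make the silyloxy-bearing carbon ketenium-like, so that C4a of 19 (the nucleophilic α-carbon of the vinylogous carbonate) attacks it and the resulting alkenylsilver carbon, which carries the chromone, closes on C7, the oxygen-stabilised electrophilic terminus, to give bridged lactone 20; without silver the same two bonds would form in a concerted but strongly asynchronous [4+2] cycloaddition led by the nucleophilic alkyne carbon at C7. Lactone 20 then loses CO2 by a retro-[4+2] reaction that is irreversible and makes ring B aromatic. The closest known reaction types are the inverse-demand Diels–Alder reaction of 2-pyrones with ynamines or alkynyl ethers followed by decarboxylation, and the silver-catalysed formal [4+2] reaction of siloxyalkynes with 1,2-diazines followed by loss of N2. Ring B is closed by an intermolecular [4+2] annulation in which C1'–C6' and C2'–C3' both form between the two components (the second bond in a six-membered closure), not by cyclisation of a chain. No stereocentre is created in 21, and the two bridgehead centres of racemic 20 vanish on decarboxylation. The step needs one orientation and one diene: both mechanistic extremes pair the silyloxy carbon with C4a and the chromonyl carbon with C7, which puts O2' next to C3', and the pyrone diene should win over the cyclic diene of the 2H-pyran ring because its C7–H terminus is unhindered and only its adduct can aromatise by losing CO2.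

Step 13
Reactants: 21 5-(tert-butyldimethylsilyloxy)-3-[2,2-dimethyl-5-(triisopropylsilyloxy)-2H-chromen-6-yl]-6-[3-methyl-3-(triethylsilyloxy)butyl]-7-(triisopropylsilyloxy)-4H-chromen-4-one
Product: 22 Kanzonol T
Conditions: Bu4NF (8 equiv), AcOH (8 equiv), THF, 0 °C → rt
Reagents that add atoms: none
Why: Fluoride cleaves the three aryl silyl ethers quickly and the tertiary TES ether more slowly; the acetic acid buffer keeps phenoxide and fluoride basicity low enough to avoid opening the chromone at C2. No acid strong enough to ionise the tertiary alcohol or the chromene is present.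

## Compound list

1 | 2,4,6-trihydroxyacetophenone | CC(=O)c1c(O)cc(O)cc1O | starting material
2 | 1-[2,6-dihydroxy-4-(triisopropylsilyloxy)phenyl]ethanone | CC(=O)c1c(O)cc(O[Si](C(C)C)(C(C)C)C(C)C)cc1O | intermediate
3 | 1-[2-(benzyloxy)-6-hydroxy-4-(triisopropylsilyloxy)phenyl]ethanone | CC(=O)c1c(O)cc(O[Si](C(C)C)(C(C)C)C(C)C)cc1OCc1ccccc1 | intermediate
4 | 1-[6-(benzyloxy)-2-hydroxy-3-iodo-4-(triisopropylsilyloxy)phenyl]ethanone | CC(=O)c1c(O)c(I)c(O[Si](C(C)C)(C(C)C)C(C)C)cc1OCc1ccccc1 | intermediate
5 | 1-[6-(benzyloxy)-2-(tert-butyldimethylsilyloxy)-3-iodo-4-(triisopropylsilyloxy)phenyl]ethanone | CC(=O)c1c(O[Si](C)(C)C(C)(C)C)c(I)c(O[Si](C(C)C)(C(C)C)C(C)C)cc1OCc1ccccc1 | intermediate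
6 | 2-methylbut-3-yn-2-ol | C#CC(C)(C)O | starting material
7 | triethyl[(2-methylbut-3-yn-2-yl)oxy]silane | C#CC(C)(C)O[Si](CC)(CC)CC | intermediate
8 | 1-[6-(benzyloxy)-2-(tert-butyldimethylsilyloxy)-3-[3-methyl-3-(triethylsilyloxy)but-1-yn-1-yl]-4-(triisopropylsilyloxy)phenyl]ethanone | CC(=O)c1c(O[Si](C)(C)C(C)(C)C)c(C#CC(C)(C)O[Si](CC)(CC)CC)c(O[Si](C(C)C)(C(C)C)C(C)C)cc1OCc1ccccc1 | intermediate
9 | 1-[2-(tert-butyldimethylsilyloxy)-6-hydroxy-3-[3-methyl-3-(triethylsilyloxy)butyl]-4-(triisopropylsilyloxy)phenyl]ethanone | CC(=O)c1c(O[Si](C)(C)C(C)(C)C)c(CCC(C)(C)O[Si](CC)(CC)CC)c(O[Si](C(C)C)(C(C)C)C(C)C)cc1O | intermediate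
10 | (E)-1-[2-(tert-butyldimethylsilyloxy)-6-hydroxy-3-[3-methyl-3-(triethylsilyloxy)butyl]-4-(triisopropylsilyloxy)phenyl]-3-(dimethylamino)prop-2-en-1-one (enaminone, not isolated) | CN(C)/C=C/C(=O)c1c(O[Si](C)(C)C(C)(C)C)c(CCC(C)(C)O[Si](CC)(CC)CC)c(O[Si](C(C)C)(C(C)C)C(C)C)cc1O | intermediate
11 | 5-(tert-butyldimethylsilyloxy)-3-iodo-6-[3-methyl-3-(triethylsilyloxy)butyl]-7-(triisopropylsilyloxy)-4H-chromen-4-one | CC(C)(O[Si](CC)(CC)CC)CCc1c(O[Si](C(C)C)(C(C)C)C(C)C)cc2occ(I)c(=O)c2c1O[Si](C)(C)C(C)(C)C | intermediate
12 | ethyl dibromoacetate | CCOC(=O)C(Br)Br | starting material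
13 | lithium ethynolate (not isolated) | [Li+].[O-]C#C | intermediate
14 | (ethynyloxy)triisopropylsilane | C#CO[Si](C(C)C)(C(C)C)C(C)C | intermediate
15 | 5-(tert-butyldimethylsilyloxy)-6-[3-methyl-3-(triethylsilyloxy)butyl]-7-(triisopropylsilyloxy)-3-[(triisopropylsilyloxy)ethynyl]-4H-chromen-4-one | CC(C)(O[Si](CC)(CC)CC)CCc1c(O[Si](C(C)C)(C(C)C)C(C)C)cc2occ(C#CO[Si](C(C)C)(C(C)C)C(C)C)c(=O)c2c1O[Si](C)(C)C(C)(C)C | intermediate
16 | 4-hydroxy-2H-pyran-2-one | O=C1C=C(O)C=CO1 | starting material
17 | 3-methylbut-2-enal | CC(C)=CC=O | starting material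
18 | 3-(3-methylbut-2-en-1-ylidene)-2H-pyran-2,4(3H)-dione (oxatriene, not isolated, alkene geometry not defined) | CC(C)=CC=C1C(=O)C=COC1=O | intermediate
19 | 2,2-dimethyl-2H,5H-pyrano[4,3-b]pyran-5-one | O=C1OC=CC2=C1C=CC(C)(C)O2 | intermediate
20 | bridged lactone: the 2-oxabicyclo[2.2.2]octa-5,7-dien-3-one formed by bonding C7 of 19 to the chromonyl alkyne carbon of 15 and C4a of 19 to the silyloxy alkyne carbon (racemic, relative configuration fixed by the bicycle, not isolated) | O=C1OC2C=C3OC(C)(C)C=CC31C(O[Si](C(C)C)(C(C)C)C(C)C)=C2c1coc2cc(O[Si](C(C)C)(C(C)C)C(C)C)c(CCC(C)(C)O[Si](CC)(CC)CC)c(O[Si](C)(C)C(C)(C)C)c2c1=O | intermediate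
21 | 5-(tert-butyldimethylsilyloxy)-3-[2,2-dimethyl-5-(triisopropylsilyloxy)-2H-chromen-6-yl]-6-[3-methyl-3-(triethylsilyloxy)butyl]-7-(triisopropylsilyloxy)-4H-chromen-4-one (tetrakis-O-silyl Kanzonol T) | CC(C)(O[Si](CC)(CC)CC)CCc1c(O[Si](C(C)C)(C(C)C)C(C)C)cc2occ(-c3ccc4OC(C)(C)C=Cc4c3O[Si](C(C)C)(C(C)C)C(C)C)c(=O)c2c1O[Si](C)(C)C(C)(C)C | intermediate
22 | Kanzonol T, 5,7-dihydroxy-3-(5-hydroxy-2,2-dimethyl-2H-chromen-6-yl)-6-(3-hydroxy-3-methylbutyl)-4H-chromen-4-one (no stereocentre) | CC(C)(O)CCc1c(O)cc2occ(-c3ccc4c(c3O)C=CC(C)(C)O4)c(=O)c2c1O | target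

## Step count and least certain steps

Total step count: 13. Longest linear sequence: 10 steps (1, 2, 3, 4, 6, 7, 8, 10, 12, 13).

**Step 12 (key step, proposed new method).**
- What may go wrong: the cycloaddition may be too slow because both partners are fairly electron-rich. Hydration, dimerisation or silyl migration of the ynol ether could then take over, as could [2+2]-type addition across the enol ether C7=C8 or cycloaddition on the 2H-pyran diene with loss of acetone. A reversed orientation would place O2' wrongly.
- Fallback (known chemistry only; sets out from 11 and 17, returns at 22): ring B is made separately and joined by Suzuki–Miyaura coupling. Commercial cyclohexane-1,3-dione (O=C1CCCC(=O)C1) is condensed with 17 under the conditions of step 11 to give 2,2-dimethyl-2,6,7,8-tetrahydro-5H-chromen-5-one F1. Dehydrogenation with DDQ in refluxing dioxane gives 2,2-dimethyl-2H-chromen-5-ol F2, and SEMCl with i-Pr2NEt gives its 2-(trimethylsilyl)ethoxymethyl ether F3. Directed ortho-lithiation with n-BuLi (C6 is the only free position ortho to the acetal oxygen) and quenching with i-PrOBpin give the pinacol boronate F4. Coupling of F4 with 11 under Pd(dppf)Cl2 and K3PO4 in dioxane–water gives the 2'-O-SEM isoflavone F5. Bu4NF in THF–DMPU at 45 °C then removes the SEM group together with the three silyl ethers and gives 22.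

**Step 9.**
- What may go wrong: deprotonation of the acidic α-hydrogen or carbonyl addition by t-BuLi may compete with bromine–lithium exchange. The unhindered carbon end of the parent ynolate may be silylated to a silylketene. The volatile product may be lost or hydrated on isolation.
- Fallback (sets out from 11, returns at 15, avoids 14 altogether): Sonogashira coupling of 11 with ethynyltrimethylsilane gives the 3-[(trimethylsilyl)ethynyl]chromone F6. AgNO3-catalysed protodesilylation in aqueous acetone, which spares silyl ethers, gives the 3-ethynylchromone F7. Deprotonation with LiN(SiMe3)2 at –78 °C gives the lithium acetylide F8, which is oxidised with lithium tert-butyl peroxide F9 (from t-BuOOH and LiN(SiMe3)2) to the lithium ynolate F10 and silylated on oxygen with TIPSOTf to give 15. The chromone must survive a lithium acetylide and a nucleophilic peroxide at low temperature, which is why this is the fallback and not the route.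

**Step 10.**
- What may go wrong: copper-mediated oxidative dimerisation of 14, amine- or water-induced loss of the ynol ether (ketene formation, hydration to the silyl arylacetate), or conjugate attack at C2 of the chromone.
- Fallback (sets out from 14 and 11, returns at 15): a copper- and amine-free Negishi coupling. 14 is deprotonated with LiN(SiMe3)2 at –78 °C to lithium [(triisopropylsilyl)oxy]acetylide F11, transmetalated with ZnCl2 to chloro{[(triisopropylsilyl)oxy]ethynyl}zinc F12 and coupled with 11 under Pd(PPh3)4 in THF at rt.

**Step 8.**
- What may go wrong: methoxide released from the amide acetal at 80 °C may cleave the hindered 5-O-TBS ether or methylate the phenol, after which ring closure loses its direction.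
- Fallback (sets out from 9, returns at 10 and thus at 11): Claisen formylation at low temperature replaces the amide acetal. 9 is treated with NaH and ethyl formate in THF at 0 °C to give, after work-up, the racemic 2-hydroxychroman-4-one F13 (the cyclic hemiacetal of the β-keto aldehyde). Me2NH in THF at rt opens it to enaminone 10, which is cyclised with I2 as in step 8.

**Step 6.**
- What may go wrong: slow oxidative addition into an electron-rich aryl iodide flanked by two bulky silyloxy groups, so that alkyne homocoupling and deiodination dominate.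
- Fallback (sets out from 4, returns at 9): the chain is attached before O5 is silylated, by B-alkyl Suzuki–Miyaura coupling. 2-Methylbut-3-en-2-ol is silylated (TESCl, imidazole) to triethyl[(2-methylbut-3-en-2-yl)oxy]silane F14 and hydroborated with 9-BBN to the B-alkyl-9-borabicyclo[3.3.1]nonane F15. Coupling of F15 with 4 under Pd(dppf)Cl2 and K3PO4 in DMF–THF gives 1-[6-(benzyloxy)-2-hydroxy-3-[3-methyl-3-(triethylsilyloxy)butyl]-4-(triisopropylsilyloxy)phenyl]ethanone F16. TBSOTf with 2,6-lutidine gives its TBS ether F17, and hydrogenolysis of the benzyl ether (H2, Pd/C) gives 9.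

## Further compounds

F1 | step 12 | 2,2-dimethyl-2,6,7,8-tetrahydro-5H-chromen-5-one | CC1(C)C=CC2=C(O1)CCCC2=O
F2 | step 12 | 2,2-dimethyl-2H-chromen-5-ol | CC1(C)C=Cc2c(O)cccc2O1
F3 | step 12 | {2-[(2,2-dimethyl-2H-chromen-5-yl)oxymethoxy]ethyl}trimethylsilane | CC1(C)C=Cc2c(OCOCC[Si](C)(C)C)cccc2O1
F4 | step 12 | 2-{2,2-dimethyl-5-[2-(trimethylsilyl)ethoxymethoxy]-2H-chromen-6-yl}-4,4,5,5-tetramethyl-1,3,2-dioxaborolane | CC1(C)C=Cc2c(OCOCC[Si](C)(C)C)c(B3OC(C)(C)C(C)(C)O3)ccc2O1
F5 | step 12 | 5-(tert-butyldimethylsilyloxy)-3-{2,2-dimethyl-5-[2-(trimethylsilyl)ethoxymethoxy]-2H-chromen-6-yl}-6-[3-methyl-3-(triethylsilyloxy)butyl]-7-(triisopropylsilyloxy)-4H-chromen-4-one | CC(C)(O[Si](CC)(CC)CC)CCc1c(O[Si](C(C)C)(C(C)C)C(C)C)cc2occ(-c3ccc4OC(C)(C)C=Cc4c3OCOCC[Si](C)(C)C)c(=O)c2c1O[Si](C)(C)C(C)(C)C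
F6 | step 9 | 5-(tert-butyldimethylsilyloxy)-6-[3-methyl-3-(triethylsilyloxy)butyl]-7-(triisopropylsilyloxy)-3-[(trimethylsilyl)ethynyl]-4H-chromen-4-one | CC(C)(O[Si](CC)(CC)CC)CCc1c(O[Si](C(C)C)(C(C)C)C(C)C)cc2occ(C#C[Si](C)(C)C)c(=O)c2c1O[Si](C)(C)C(C)(C)C
F7 | step 9 | 5-(tert-butyldimethylsilyloxy)-3-ethynyl-6-[3-methyl-3-(triethylsilyloxy)butyl]-7-(triisopropylsilyloxy)-4H-chromen-4-one | CC(C)(O[Si](CC)(CC)CC)CCc1c(O[Si](C(C)C)(C(C)C)C(C)C)cc2occ(C#C)c(=O)c2c1O[Si](C)(C)C(C)(C)C
F8 | step 9 | lithium acetylide of F7 | [Li+].[C-]#Cc1coc2cc(O[Si](C(C)C)(C(C)C)C(C)C)c(CCC(C)(C)O[Si](CC)(CC)CC)c(O[Si](C)(C)C(C)(C)C)c2c1=O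
F9 | step 9 | lithium tert-butyl peroxide | [Li+].[O-]OC(C)(C)C
F10 | step 9 | lithium 2-{5-(tert-butyldimethylsilyloxy)-6-[3-methyl-3-(triethylsilyloxy)butyl]-4-oxo-7-(triisopropylsilyloxy)-4H-chromen-3-yl}ethynolate | [Li+].[O-]C#Cc1coc2cc(O[Si](C(C)C)(C(C)C)C(C)C)c(CCC(C)(C)O[Si](CC)(CC)CC)c(O[Si](C)(C)C(C)(C)C)c2c1=O
F11 | step 10 | lithium [(triisopropylsilyl)oxy]acetylide | [Li+].[C-]#CO[Si](C(C)C)(C(C)C)C(C)C
F12 | step 10 | chloro{[(triisopropylsilyl)oxy]ethynyl}zinc | Cl[Zn]C#CO[Si](C(C)C)(C(C)C)C(C)C
F13 | step 8 | 5-(tert-butyldimethylsilyloxy)-2-hydroxy-6-[3-methyl-3-(triethylsilyloxy)butyl]-7-(triisopropylsilyloxy)chroman-4-one (racemic) | CC(C)(O[Si](CC)(CC)CC)CCc1c(O[Si](C(C)C)(C(C)C)C(C)C)cc2OC(O)CC(=O)c2c1O[Si](C)(C)C(C)(C)C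
F14 | step 6 | triethyl[(2-methylbut-3-en-2-yl)oxy]silane | C=CC(C)(C)O[Si](CC)(CC)CC
F15 | step 6 | 9-[3-methyl-3-(triethylsilyloxy)butyl]-9-borabicyclo[3.3.1]nonane | CC(C)(CCB1C2CCCC1CCC2)O[Si](CC)(CC)CC
F16 | step 6 | 1-[6-(benzyloxy)-2-hydroxy-3-[3-methyl-3-(triethylsilyloxy)butyl]-4-(triisopropylsilyloxy)phenyl]ethanone | CC(=O)c1c(O)c(CCC(C)(C)O[Si](CC)(CC)CC)c(O[Si](C(C)C)(C(C)C)C(C)C)cc1OCc1ccccc1
F17 | step 6 | 1-[6-(benzyloxy)-2-(tert-butyldimethylsilyloxy)-3-[3-methyl-3-(triethylsilyloxy)butyl]-4-(triisopropylsilyloxy)phenyl]ethanone | CC(=O)c1c(O[Si](C)(C)C(C)(C)C)c(CCC(C)(C)O[Si](CC)(CC)CC)c(O[Si](C(C)C)(C(C)C)C(C)C)cc1OCc1ccccc1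
A1 | alternative 1 | 5,7,2'-tris-O-methoxymethyl Kanzonol T | CC(C)(O)CCc1c(OCOC)cc2occ(-c3ccc4OC(C)(C)C=Cc4c3OCOC)c(=O)c2c1OCOC
A2 | alternative 1 | 4-(3-hydroxy-3-methylbutyl)-3,5-bis(methoxymethoxy)-2-(trimethylsilyl)phenyl trifluoromethanesulfonate | CC(C)(O)CCc1c(OCOC)cc(OS(=O)(=O)C(F)(F)F)c([Si](C)(C)C)c1OCOC
A3 | alternative 1 | 4-(3-hydroxy-3-methylbutyl)-3,5-bis(methoxymethoxy)benzyne (triple bond between the former silyl and triflate carbons) | CC(C)(O)CCC1=C(OCOC)C#CC=C1OCOC
A4 | alternative 1 | methyl 2-[5-(methoxymethoxy)-2,2-dimethyl-2H-chromen-6-yl]-3-oxopropanoate | COC(=O)C(C=O)c1ccc2OC(C)(C)C=Cc2c1OCOC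
A5 | alternative 2 | 2'-O-allyl Kanzonol T | CC(C)(O)CCc1c(O)cc2occ(-c3ccc4OC(C)(C)C=Cc4c3OCC=C)c(=O)c2c1O
A6 | alternative 2 | methyl 5-[5-(allyloxy)-2,2-dimethyl-2H-chromen-6-yl]-2-methyl-4-oxo-4H-pyran-3-carboxylate | COC(=O)c1c(C)occ(-c2ccc3OC(C)(C)C=Cc3c2OCC=C)c1=O
A7 | alternative 2 | 6,6-dimethyltetrahydro-2H-pyran-2-one | CC1(C)CCCC(=O)O1
A8 | alternative 3 | 2-(trimethylsilyl)-5,7,2'-tris-O-(tert-butyldimethylsilyl) Kanzonol T | CC(C)(O)CCc1c(O[Si](C)(C)C(C)(C)C)cc2oc([Si](C)(C)C)c(-c3ccc4OC(C)(C)C=Cc4c3O[Si](C)(C)C(C)(C)C)c(=O)c2c1O[Si](C)(C)C(C)(C)C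
A9 | alternative 3 | 4,6-bis(tert-butyldimethylsilyloxy)-2-hydroxy-5-(3-hydroxy-3-methylbutyl)benzaldehyde | CC(C)(O)CCc1c(O[Si](C)(C)C(C)(C)C)cc(O)c(C=O)c1O[Si](C)(C)C(C)(C)C
A10 | alternative 3 | tert-butyl{[2,2-dimethyl-6-[(trimethylsilyl)ethynyl]-2H-chromen-5-yl]oxy}dimethylsilane | C[Si](C)(C)C#Cc1ccc2OC(C)(C)C=Cc2c1O[Si](C)(C)C(C)(C)C
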